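Ring A, the cyclohexa-2,5-dienone, is numbered C1 (C=O), C2 (CMe), C3 (side-chain carbon), C4 (quaternary), C5 (CH), C6 (CMe). Everything rests on the tetrasubstituted C2=C3 olefin. Its ring neighbours C1 and C4 are cis, so C1 and the C7 alkenyl chain are trans, which is the signature of an anti addition across a propynyl group on C4. One palladium-catalysed operation lets that alkyne attack a (Z)-enal carbon (C1–C2, ring closure) and couples the resulting C3–palladium bond with the side-chain boronic acid (C3–C7). The precursor is an acyclic (Z)-alkynal carrying the pyrone and the C4 stereocentre, which is set by copper-catalysed allylic alkynylation.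

Key step: step 17

Assumption: the side chain is numbered C7 (olefinic CMe), C8 (olefinic CH), C9 (CHMe stereocentre), C10 (ketone carbon). The enantiomer of the NHC precursor in step 7 is the one that gives (S) at C4, to be confirmed on the first batch.

Step 1
Reactants: 1 methyl 2-methyl-3-oxopentanoate; 2 N-methoxy-N-methylpropanamide
Product: 3 methyl 2,4-dimethyl-3,5-dioxoheptanoate (mixture of stereoisomers)
Conditions: LiN(i-Pr)2 (2.2 equiv), THF, -78 to 0 °C; 2, -78 °C to rt; aq. HCl
Reagents that add atoms: none
Why: The γ-carbon of the β-keto ester dianion is its most nucleophilic site and the N-methoxy-N-methylamide stops at the chelated tetrahedral adduct, so one clean γ-acylation (dianion Claisen-type acylation) is expected; the two stereocentres vanish in step 2.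

Step 2
Reactants: 3 methyl 2,4-dimethyl-3,5-dioxoheptanoate
Product: 4 6-ethyl-4-hydroxy-3,5-dimethyl-2H-pyran-2-one
Conditions: DBU, toluene, reflux
Reagents that add atoms: none
Why: Enolisation and lactonisation of the C5 enol oxygen onto the ester (triketide cyclisation to a 4-hydroxy-2-pyrone) is driven by loss of methanol and by the aromatic character of the product.

Step 3
Reactants: 4 6-ethyl-4-hydroxy-3,5-dimethyl-2H-pyran-2-one
Product: 5 6-ethyl-2-methoxy-3,5-dimethyl-4H-pyran-4-one
Conditions: MeOTf, CH2Cl2, rt; aq. NaHCO3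
Reagents that add atoms: methyl trifluoromethanesulfonate COS(=O)(=O)C(F)(F)F
Why: The hard methylating agent attacks the most basic oxygen, the lactone carbonyl, and the 2-methoxy-4-hydroxypyrylium salt loses a proton on work-up to give the 2-methoxy-4-pyrone (regioselective O-methylation).

Step 4
Reactants: 5 6-ethyl-2-methoxy-3,5-dimethyl-4H-pyran-4-one; 6 (tert-butyldimethylsilyloxy)acetaldehyde
Product: 9 6-[(E)-4-(tert-butyldimethylsilyloxy)but-2-en-2-yl]-2-methoxy-3,5-dimethyl-4H-pyran-4-one, via aldol adduct 7 (not isolated), via aldol mesylate 8 (not isolated)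
Conditions: LiN(SiMe3)2, THF, -78 °C; 6; MsCl, -78 to 0 °C; DBU, rt
Reagents that add atoms: none
Why: The CH2 of the 6-ethyl group is vinylogously acidic, so its anion adds to the aldehyde (vinylogous aldol addition), and E1cB loss of mesylate gives the conjugated olefin, whose (E) geometry keeps the CH2OSi group away from the pyrone.

Step 5
Reactants: 9 (E)-allylic silyl ether
Product: 10 6-[(E)-4-hydroxybut-2-en-2-yl]-2-methoxy-3,5-dimethyl-4H-pyran-4-one
Conditions: HF·pyridine, THF, 0 °C to rt
Reagents that add atoms: none
Why: Fluoride-driven cleavage of a primary silyl ether under mildly acidic conditions leaves the pyrone and the olefin geometry untouched (desilylation).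

Step 6
Reactants: 10 (E)-allylic alcohol
Product: 11 diethyl (E)-3-(6-methoxy-3,5-dimethyl-4-oxo-4H-pyran-2-yl)but-2-enyl phosphate
Conditions: ClP(O)(OEt)2, Et3N, DMAP (10 mol%), CH2Cl2, 0 °C
Reagents that add atoms: diethyl chlorophosphate CCOP(=O)(Cl)OCC
Why: DMAP-catalysed O-phosphorylation of a primary allylic alcohol is fast at 0 °C, and the weak amine base should not trigger elimination.

Step 7
Reactants: 11 (E)-allylic phosphate; 12 propyne
Product: 14 2-methoxy-3,5-dimethyl-6-[(3S)-3-methylhex-1-en-4-yn-3-yl]-4H-pyran-4-one, via diisobutyl(prop-1-ynyl)aluminium 13 (not isolated)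
Conditions: 12, i-Bu2AlH, Et3N (5 mol%), hexanes, 0 to 22 °C; then 11, chiral sulfonate-bearing imidazolinium salt (NHC precursor, 2.5 mol%), CuCl2·2H2O (5 mol%), THF, -15 °C
Reagents that add atoms: none
Why: Copper-catalysed enantioselective allylic substitution with an alkynylaluminium reagent delivers the alkynyl group SN2' to the γ,γ-disubstituted carbon of an aryl-type allylic phosphate, and the sulfonate-bridged NHC–copper complex selects the olefin face, which sets the quaternary centre C4 as (S).

Step 8
Reactants: 14 (S)-1,4-enyne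
Product: 15 (2S)-2-(6-methoxy-3,5-dimethyl-4-oxo-4H-pyran-2-yl)-2-methylpent-3-ynal
Conditions: OsO4 (2 mol%), NaIO4 (4 equiv), 2,6-lutidine, dioxane/H2O 3:1, rt
Reagents that add atoms: sodium periodate [Na+].[O-]I(=O)(=O)=O (oxygen, relayed through OsO4)
Why: In the Lemieux–Johnson cleavage the monosubstituted vinyl group reacts far faster than the alkyne or the tetrasubstituted pyrone olefins, and C4 has no hydrogen and cannot epimerise.

Step 9
Reactants: 15 (S)-α-quaternary aldehyde; 16 methyl 2-[bis(2,2,2-trifluoroethoxy)phosphoryl]propanoate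
Product: 17 methyl (2Z,4S)-4-(6-methoxy-3,5-dimethyl-4-oxo-4H-pyran-2-yl)-2,4-dimethylhept-2-en-5-ynoate
Conditions: KN(SiMe3)2, 18-crown-6, THF, -78 °C; 15
Reagents that add atoms: none
Why: In the Still–Gennari olefination the electron-poor phosphonate eliminates quickly and irreversibly from the kinetic adduct, so the ester carbon C1 ends up cis to C4, and bulky non-enolisable aldehydes usually enhance this (Z) preference.

Step 10
Reactants: 17 (Z)-enoate
Product: 18 (2Z,4S)-allylic alcohol, 6-[(2Z,4S)-1-hydroxy-2,4-dimethylhept-2-en-5-yn-4-yl]-2-methoxy-3,5-dimethyl-4H-pyran-4-one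
Conditions: i-Bu2AlH (2.5 equiv), CH2Cl2, -78 °C; aq. potassium sodium tartrate
Reagents that add atoms: none
Why: 1,2-Reduction of an enoate by i-Bu2AlH at low temperature is faster than attack on the vinylogous carbonate carbonyl of the 2-methoxy-4-pyrone and keeps the olefin geometry.

Step 11
Reactants: 18 (Z)-allylic alcohol
Product: 19 (2Z,4S)-4-(6-methoxy-3,5-dimethyl-4-oxo-4H-pyran-2-yl)-2,4-dimethylhept-2-en-5-ynal
Conditions: MnO2 (20 equiv), CH2Cl2, rt, dark
Reagents that add atoms: none
Why: Neutral heterogeneous allylic oxidation gives the (Z)-enal without acid or base that could isomerise it to the (E)-enal.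

Step 12
Reactants: 20 pent-3-yn-2-one
Product: 21 (R)-pent-3-yn-2-ol
Conditions: Ru[(R,R)-TsDPEN](p-cymene) (0.5 mol%), i-PrOH, 28 °C
Reagents that add atoms: none
Why: Noyori asymmetric transfer hydrogenation reduces alkynyl methyl ketones at the carbonyl only, and the (R,R) catalyst delivers hydride to the face that gives the (R)-carbinol.

Step 13
Reactants: 21 (R)-pent-3-yn-2-ol
Product: 22 (R)-pent-3-yn-2-yl methanesulfonate
Conditions: MsCl, Et3N, CH2Cl2, -78 °C
Reagents that add atoms: methanesulfonyl chloride CS(=O)(=O)Cl
Why: O-Sulfonylation does not touch the C–O bond, so the configuration is retained.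

Step 14
Reactants: 22 (R)-propargylic mesylate; 23 propanal
Product: 25 (3R,4S)-4-methylhept-5-yn-3-ol, via ethyl(allenyl)zinc 24 (not isolated)
Conditions: Pd(OAc)2 (5 mol%), PPh3 (5 mol%), Et2Zn (3 equiv), THF, -78 to -20 °C
Reagents that add atoms: none
Why: Zerovalent palladium displaces the mesylate anti (SN2'), transmetallation to zinc keeps the allene axis, and the allenylzinc adds to propanal through a cyclic SE2' transition state, so C9 is set as (S) with net inversion of 22 and the anti C9/C10 relationship follows from the equatorial ethyl group.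

Step 15
Reactants: 25 (3R,4S)-4-methylhept-5-yn-3-ol
Product: 26 (3R,4S,5Z)-4-methyl-6-(4,4,5,5-tetramethyl-1,3,2-dioxaborolan-2-yl)hept-5-en-3-ol
Conditions: B2pin2 (1.1 equiv), CuCl (5 mol%), Xantphos (5 mol%), NaOt-Bu (10 mol%), MeOH (2 equiv), THF, rt
Reagents that add atoms: bis(pinacolato)diboron CC1(C)OB(OC1(C)C)B1OC(C)(C)C(C)(C)O1
Why: Copper-catalysed hydroboration is a syn borylcupration–protonation that puts boron on the less hindered, methyl-bearing alkyne carbon C7, which gives boron trans to C9 and tolerates the free alcohol.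

Step 16
Reactants: 26 alkenyl pinacol boronate
Product: 27 [(2Z,4S,5R)-5-hydroxy-4-methylhept-2-en-2-yl]boronic acid
Conditions: NaIO4 (3 equiv), NH4OAc (3 equiv), acetone/H2O 1:1, rt
Reagents that add atoms: water O
Why: Periodate removes pinacol from the hydrolysis equilibrium by glycol cleavage, and the isolated secondary alcohol and the olefin are inert to it.

Step 17
Reactants: 19 (2Z,4S)-alkynal; 27 alkenylboronic acid
Product: 28 dienol diol, 6-{(1S)-4-hydroxy-2-[(2E,4S,5R)-5-hydroxy-4-methylhept-2-en-2-yl]-1,3,5-trimethylcyclohexa-2,5-dien-1-yl}-2-methoxy-3,5-dimethyl-4H-pyran-4-one (both C1 carbinol epimers)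
Conditions: Pd2(dba)3·CHCl3 (5 mol%), PCy3 (20 mol%), 27 (1.5 equiv), degassed MeOH, 65 °C; used at once
Reagents that add atoms: none
Why: Zerovalent palladium bound to the propynyl triple bond makes C2 nucleophilic, and C2 attacks the formyl carbon C1 (activated by hydrogen bonding to methanol and the boronic acid) from the side opposite the metal, which forms C1–C2 and leaves a divalent alkenylpalladium alkoxide at C3; transmetallation with 27 and reductive elimination then form C3–C7 with retention. The closest known reaction type is the palladium/monophosphine-catalysed trans-selective alkylative cyclisation of 5-alkynals with organoboronic acids, which gives 2,3-disubstituted cyclohex-2-enols. Ring A closes in the 6-endo-dig mode. The only new stereocentre, carbinol C1, is uncontrolled and is erased in step 18, while C4, C9 and C10 are spectators and the C5=C6 and C7=C8 geometries are retained. The step needs anti rather than syn addition and endo rather than 5-exo closure: anti addition is inherent in the mechanism and is the only topology that places C1 and C4 cis in a six-membered ring, and endo closure should be helped by electron-rich PCy3, by the small methyl cap on C2, by the cis C5=C6 olefin that holds C1 over the alkyne, and by the strain and crowding of the alternative 4-alkylidenecyclopentenol, whose new bond would lie next to quaternary C4. Base-free methanol tolerates the free C10 alcohol and the pyrone.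

Step 18
Reactants: 28 dienol diol
Product: 29 target, 2-methoxy-3,5-dimethyl-6-{(1S)-1,3,5-trimethyl-2-[(2E,4S)-4-methyl-5-oxohept-2-en-2-yl]-4-oxocyclohexa-2,5-dien-1-yl}-4H-pyran-4-one
Conditions: DMP (3 equiv), NaHCO3 (10 equiv), CH2Cl2, 0 °C
Reagents that add atoms: none
Why: The buffered Dess–Martin oxidation converts both secondary carbinols (C1 and C10) in one operation under non-acidic, non-basic conditions, so the dienol is not ionised and the newly formed α-stereocentre C9 of the β,γ-unsaturated ketone is not epimerised.

Compound list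
1 | methyl 2-methyl-3-oxopentanoate | CCC(=O)C(C)C(=O)OC | starting material
2 | N-methoxy-N-methylpropanamide | CCC(=O)N(C)OC | starting material
3 | methyl 2,4-dimethyl-3,5-dioxoheptanoate | CCC(=O)C(C)C(=O)C(C)C(=O)OC | intermediate
4 | 6-ethyl-4-hydroxy-3,5-dimethyl-2H-pyran-2-one | CCc1oc(=O)c(C)c(O)c1C | intermediate
5 | 6-ethyl-2-methoxy-3,5-dimethyl-4H-pyran-4-one | CCc1oc(OC)c(C)c(=O)c1C | intermediate
6 | (tert-butyldimethylsilyloxy)acetaldehyde | O=CCO[Si](C)(C)C(C)(C)C | starting material
7 | aldol adduct (formed as its lithium alkoxide, not isolated) | CC(C(O)CO[Si](C)(C)C(C)(C)C)c1oc(OC)c(C)c(=O)c1C | intermediate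
8 | aldol mesylate (not isolated) | CC(C(CO[Si](C)(C)C(C)(C)C)OS(C)(=O)=O)c1oc(OC)c(C)c(=O)c1C | intermediate
9 | (E)-allylic silyl ether | CC(C)(C)[Si](C)(C)OC/C=C(\C)c1oc(OC)c(C)c(=O)c1C | intermediate
10 | (E)-allylic alcohol | OC/C=C(\C)c1oc(OC)c(C)c(=O)c1C | intermediate
11 | (E)-allylic diethyl phosphate | CCOP(=O)(OCC)OC/C=C(\C)c1oc(OC)c(C)c(=O)c1C | intermediate
12 | propyne | CC#C | starting material
13 | diisobutyl(prop-1-ynyl)aluminium (not isolated) | CC#C[Al](CC(C)C)CC(C)C | intermediate
14 | (S)-1,4-enyne with quaternary C4 | C=C[C@](C#CC)(C)c1oc(OC)c(C)c(=O)c1C | intermediate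
15 | (S)-α-quaternary aldehyde | O=C[C@](C#CC)(C)c1oc(OC)c(C)c(=O)c1C | intermediate
16 | methyl 2-[bis(2,2,2-trifluoroethoxy)phosphoryl]propanoate | COC(=O)C(C)P(=O)(OCC(F)(F)F)OCC(F)(F)F | starting material
17 | (2Z,4S)-enoate | COC(=O)/C(C)=C\[C@](C#CC)(C)c1oc(OC)c(C)c(=O)c1C | intermediate
18 | (2Z,4S)-allylic alcohol | OC/C(C)=C\[C@](C#CC)(C)c1oc(OC)c(C)c(=O)c1C | intermediate
19 | (2Z,4S)-alkynal | O=C/C(C)=C\[C@](C#CC)(C)c1oc(OC)c(C)c(=O)c1C | intermediate
20 | pent-3-yn-2-one | CC#CC(C)=O | starting material
21 | (R)-pent-3-yn-2-ol | C[C@@H](O)C#CC | intermediate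
22 | (R)-pent-3-yn-2-yl methanesulfonate | C[C@@H](OS(C)(=O)=O)C#CC | intermediate
23 | propanal | CCC=O | starting material
24 | ethyl(penta-2,3-dien-2-yl)zinc, single allene axis (not isolated) | CC[Zn]C(C)=[C@]=C(C)[H] | intermediate
25 | (3R,4S)-4-methylhept-5-yn-3-ol | CC[C@@H](O)[C@@H](C)C#CC | intermediate
26 | (3R,4S,5Z)-alkenyl pinacol boronate | CC[C@@H](O)[C@@H](C)/C=C(\C)B1OC(C)(C)C(C)(C)O1 | intermediate
27 | (2Z,4S,5R)-alkenylboronic acid | CC[C@@H](O)[C@@H](C)/C=C(\C)B(O)O | intermediate
28 | dienol diol (C1 epimers) | CC[C@@H](O)[C@@H](C)/C=C(\C)C1=C(C)C(O)C(C)=C[C@]1(C)c1oc(OC)c(C)c(=O)c1C | intermediate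
29 | CNP0276209.1 | CCC(=O)[C@@H](C)/C=C(\C)C1=C(C)C(=O)C(C)=C[C@]1(C)c1oc(OC)c(C)c(=O)c1C | target

Total step count: 18. Longest linear sequence: 13 (steps 1–11, 17, 18). The side-chain branch (steps 12–16) has 5 steps.

Steps most likely to fail

Step 17. Three processes could defeat the closure.
- The ring may close through the inner alkyne carbon (5-exo), because palladium then sits on the less hindered carbon.
- Transmetallation and reductive elimination at C3, next to quaternary C4, may be slow enough for protodepalladation to win.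
- The product dienol may ionise in hot methanol.

The fallback sets out from 17 and 27 and comes back at 29. It keeps the same ring-closing bond but makes C3–C7 first and closes at the acyl oxidation level.
- Gold-catalysed hydration of 17 (AuCl(PPh3), AgOTf, wet dioxane), steered to C3 by participation of the ester carbonyl oxygen, would give the ethyl ketone F1.
- KN(SiMe3)2 and N-(5-chloro-2-pyridyl)bis(trifluoromethanesulfonimide) would give the (Z)-enol triflate F2.
- Suzuki–Miyaura coupling with 27 (Pd(PPh3)4, K3PO4, dioxane/H2O) would give the triene ester F3.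
- Me3SnOH would give the triene acid F4.
- Trifluoroacetic anhydride in CH2Cl2 at 0 °C would mask the C10 alcohol and activate the acid. The diene terminus C2 then attacks the acyl carbon C1 (intramolecular Friedel–Crafts-type acylation through the C3–C7–C8 allyl cation, with loss of the C2 proton) to give the dienone trifluoroacetate F5.
- NaHCO3 in methanol would give the hydroxy dienone F6, which DMP oxidises to 29.

Step 7. Direct SN2 substitution may compete, phosphate may be lost by 1,4-elimination through the acidic C4 methyl group, and the alane may bind the pyrone carbonyl and erode facial selectivity. The fallback sets out from 5 and comes back at 17, and it treats C4 as a nucleophile.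
- C-formylation of the anion of 5 (LiN(SiMe3)2, ethyl formate) would give the enolisable aldehyde F7.
- Electrophilic ethynylation with 1-[(trimethylsilyl)ethynyl]-1,2-benziodoxol-3(1H)-one and KF under a chiral N-spiro binaphthyl quaternary ammonium phase-transfer catalyst would give the ethynyl aldehyde F8.
- Still–Gennari olefination with 16 would give the terminal alkyne ester F9.
- LiN(SiMe3)2 followed by MeI caps the alkyne and gives 17.

Step 18. Traces of acid may ionise the dienol and trigger a 1,2-shift to an arene (dienol–benzene rearrangement). C9 may also epimerise once the ketone is present. The fallback sets out from 26 and 19 and comes back at 29, and it moves the C10 oxidation ahead of the coupling.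
- DMP oxidation of 26 would give the keto boronate F10.
- NaIO4 and NH4OAc would give the keto boronic acid F11.
- The conditions of step 17 with 19 would give the keto dienol F12.
- The filtered crude solution is oxidised directly with neutral MnO2, which is selective for the bis-allylic carbinol, to give 29.

Further compounds
F1 | step 17 | ethyl ketone, methyl (2Z)-4-(pyranyl)-2,4-dimethyl-5-oxohept-2-enoate, C4 as in 17 | COC(=O)/C(C)=C\[C@](C(=O)CC)(C)c1oc(OC)c(C)c(=O)c1C
F2 | step 17 | (Z)-enol triflate | COC(=O)/C(C)=C\[C@](/C(OS(=O)(=O)C(F)(F)F)=C/C)(C)c1oc(OC)c(C)c(=O)c1C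
F3 | step 17 | triene ester | COC(=O)/C(C)=C\[C@](/C(=C/C)/C(C)=C/[C@H](C)[C@H](O)CC)(C)c1oc(OC)c(C)c(=O)c1C
F4 | step 17 | triene acid | OC(=O)/C(C)=C\[C@](/C(=C/C)/C(C)=C/[C@H](C)[C@H](O)CC)(C)c1oc(OC)c(C)c(=O)c1C
F5 | step 17 | dienone trifluoroacetate | CC[C@@H](OC(=O)C(F)(F)F)[C@@H](C)/C=C(\C)C1=C(C)C(=O)C(C)=C[C@]1(C)c1oc(OC)c(C)c(=O)c1C
F6 | step 17 | hydroxy dienone | CC[C@@H](O)[C@@H](C)/C=C(\C)C1=C(C)C(=O)C(C)=C[C@]1(C)c1oc(OC)c(C)c(=O)c1C
F7 | step 7 | 2-(6-methoxy-3,5-dimethyl-4-oxo-4H-pyran-2-yl)propanal | CC(C=O)c1oc(OC)c(C)c(=O)c1C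
F8 | step 7 | (S)-ethynyl aldehyde | O=C[C@](C#C)(C)c1oc(OC)c(C)c(=O)c1C
F9 | step 7 | terminal alkyne (Z)-enoate | COC(=O)/C(C)=C\[C@](C#C)(C)c1oc(OC)c(C)c(=O)c1C
F10 | step 18 | keto boronate | CCC(=O)[C@@H](C)/C=C(\C)B1OC(C)(C)C(C)(C)O1
F11 | step 18 | keto boronic acid | CCC(=O)[C@@H](C)/C=C(\C)B(O)O
F12 | step 18 | keto dienol (C1 epimers) | CCC(=O)[C@@H](C)/C=C(\C)C1=C(C)C(O)C(C)=C[C@]1(C)c1oc(OC)c(C)c(=O)c1C
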